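**Assumption (one line):** ring carbons are numbered as in the cyathane diterpenes (ring A = C1–C4 + C9, ring B = C4–C9, ring C = C5, C6, C10–C14; C17 = the acetoxymethyl carbon on C9); "β" is the face carrying C17, and the Why lines use this numbering.

**Retrosynthetic overview**
1. Target ⇐ butenolide ketone 20: a ketyl radical at C4 adds to the butenolide β-carbon C3, closing ring A last and setting C3 and C4; loss of silyloxide from the resulting enolate unveils the exo-methylene.
2. 20 ⇐ aldehyde 15 + β-iodoacrylate 18 (asymmetric Nozaki–Hiyama–Kishi coupling/lactonisation sets C2).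
3. 15 ⇐ trans-fused B/C ketone 10: allylation, then axial hydroxymethylation/acetylation at C9, epoxidation, ozonolysis.
4. 10 ⇐ 3-methylcyclohexane-1,2-dione: Pd-catalysed O-crotylation/Claisen (C6), Grignard addition, ring-closing metathesis (ring C), α-deoxygenation (C5).
5. Ring order: B (starting material) → C → lactone → A.

**Route**

Step 1
Reactants: 1 2-hydroxy-3-methylcyclohex-2-en-1-one (enol form of 3-methylcyclohexane-1,2-dione); 2 (E)-but-2-en-1-yl methyl carbonate
Product: 3 (S)-2-(but-3-en-2-yloxy)-3-methylcyclohex-2-en-1-one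
Conditions: Pd2(dba)3·CHCl3 (1 mol %), (S,S)-DACH-phenyl Trost ligand (3 mol %), CH2Cl2, 20 °C
Reagents that add atoms: none
Why: Tsuji–Trost asymmetric allylic alkylation, in which the acidic enol oxygen attacks the more substituted terminus of the π-crotylpalladium complex inside the chiral ligand pocket (the antipodal ligand would give ent-3), creating the (S) allylic ether carbon that later relays chirality to C6.

Step 2
Reactants: 3 (S)-2-(but-3-en-2-yloxy)-3-methylcyclohex-2-en-1-one
Product: 4 (S)-6-[(E)-but-2-en-1-yl]-2-hydroxy-6-methylcyclohex-2-en-1-one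
Conditions: toluene, 170 °C, sealed tube
Reagents that add atoms: none
Why: Claisen rearrangement through a chair transition state with the ether methyl pseudo-equatorial transfers the (S) ether centre suprafacially to the new quaternary carbon (S, the future C6 with its angular methyl) and gives the E-butenyl chain, the 1,2-dione then re-enolising away from the quaternary centre.

Step 3
Reactants: 4 (S)-6-[(E)-but-2-en-1-yl]-2-hydroxy-6-methylcyclohex-2-en-1-one; 5 4-bromo-2-methylbut-1-ene
Product: 8 (3S)-3-[(E)-but-2-en-1-yl]-2-hydroxy-3-methyl-2-(3-methylbut-3-en-1-yl)cyclohexan-1-one (both C2 epimers), via silyl enol ether 6 (not isolated), via tertiary carbinol 7 (not isolated)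
Conditions: Me3SiCl, Et3N, THF, 0 °C; then CH2=C(CH3)CH2CH2MgBr (from 5 and Mg) premixed with CeCl3, −78 → 0 °C; then 1 M HCl, 20 °C
Reagents that add atoms: none
Why: Silyl capping of the enol and CeCl3-assisted Grignard 1,2-addition to the neopentyl ketone install the C10–C12 chain, and acid hydrolysis of the silyl enol ether unveils the C4 ketone as an α-ketol whose uncontrolled carbinol centre is erased in step 5.

Step 4
Reactants: 8 (3S)-3-[(E)-but-2-en-1-yl]-2-hydroxy-3-methyl-2-(3-methylbut-3-en-1-yl)cyclohexan-1-one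
Product: 9 (4aS)-9a-hydroxy-4a,7-dimethyl-2,3,4,4a,5,8,9,9a-octahydro-1H-benzo[7]annulen-1-one (both C9a epimers)
Conditions: second-generation Grubbs catalyst (5 mol %), CH2Cl2, 40 °C
Reagents that add atoms: none
Why: Ring-closing metathesis between the 1,1-disubstituted and the internal olefin closes ring C as the trisubstituted (necessarily Z) cycloheptene with loss of propene.

Step 5
Reactants: 9 (4aS)-9a-hydroxy-4a,7-dimethyl-2,3,4,4a,5,8,9,9a-octahydro-1H-benzo[7]annulen-1-one
Product: 10 (4aS,9aS)-4a,7-dimethyl-2,3,4,4a,5,8,9,9a-octahydro-1H-benzo[7]annulen-1-one (trans ring fusion)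
Conditions: SmI2 (2.5 equiv), THF–MeOH, −78 °C
Reagents that add atoms: none
Why: SmI2 reductive cleavage of the C–O bond α to the ketone (α-deoxygenation) funnels both carbinol epimers into one samarium enolate, which methanol is expected to protonate kinetically on the face opposite the pseudo-axial angular methyl, giving H-5 anti to the C6 methyl (trans B/C fusion).

Step 6
Reactants: 10 (4aS,9aS)-4a,7-dimethyl-2,3,4,4a,5,8,9,9a-octahydro-1H-benzo[7]annulen-1-one
Product: 11 (4aS,9aS)-2-allyl-4a,7-dimethyl-2,3,4,4a,5,8,9,9a-octahydro-1H-benzo[7]annulen-1-one (C2 epimers)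
Conditions: LiN(i-Pr)2, THF, −78 °C; allyl bromide, −78 → 0 °C
Reagents that add atoms: allyl bromide (C=CCBr)
Why: Kinetic deprotonation occurs at the unhindered C9 methylene rather than the neopentyl C5 methine, and enolate alkylation brings in the C1–C2 arm as an allyl group whose configuration is erased in step 7.

Step 7
Reactants: 11 (4aS,9aS)-2-allyl-4a,7-dimethyl-2,3,4,4a,5,8,9,9a-octahydro-1H-benzo[7]annulen-1-one
Product: 13 [(2S,4aS,9aS)-2-allyl-4a,7-dimethyl-1-oxo-2,3,4,4a,5,8,9,9a-octahydro-1H-benzo[7]annulen-2-yl]methyl acetate, via hydroxymethyl ketone 12 (not isolated)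
Conditions: LiN(i-Pr)2, THF, −78 °C; CH2O (gas from cracked paraformaldehyde), −78 °C; then Ac2O, −78 → 0 °C
Reagents that add atoms: formaldehyde (C=O); acetic anhydride (CC(=O)OC(C)=O)
Why: Crossed aldol (hydroxymethylation) of the C9 enolate with monomeric formaldehyde follows the axial, chair-like trajectory on the face opposite the axial C6 methyl, so C17 ends axial (β) and the allyl arm equatorial (9S), and in situ acetylation of the aldolate blocks retro-aldol and installs the final acetate.

Step 8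
Reactants: 13 [(2S,4aS,9aS)-2-allyl-4a,7-dimethyl-1-oxo-2,3,4,4a,5,8,9,9a-octahydro-1H-benzo[7]annulen-2-yl]methyl acetate
Product: 14 [(2S,4aS,6R,7S,9aS)-2-allyl-6,7-epoxy-4a,7-dimethyl-1-oxodecahydro-1H-benzo[7]annulen-2-yl]methyl acetate
Conditions: mCPBA, CH2Cl2, 0 °C
Reagents that add atoms: mCPBA (OOC(=O)c1cccc(Cl)c1)
Why: Prilezhaev epoxidation, in which the peracid picks the electron-rich trisubstituted ring olefin over the monosubstituted allyl group and adds to the cycloheptene face opposite the angular C6 methyl, giving the 12β,13β-epoxide of the target.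

Step 9
Reactants: 14 [(2S,4aS,6R,7S,9aS)-2-allyl-6,7-epoxy-4a,7-dimethyl-1-oxodecahydro-1H-benzo[7]annulen-2-yl]methyl acetate
Product: 15 [(2S,4aS,6R,7S,9aS)-6,7-epoxy-4a,7-dimethyl-1-oxo-2-(2-oxoethyl)decahydro-1H-benzo[7]annulen-2-yl]methyl acetate
Conditions: O3, CH2Cl2, −78 °C; then PPh3, −78 → 20 °C
Reagents that add atoms: ozone ([O-][O+]=O)
Why: Ozonolysis with reductive work-up cleaves the only remaining C=C to the C2 aldehyde without touching ketone, acetate or epoxide.

Step 10
Reactants: 16 methyl propiolate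
Product: 17 methyl (Z)-2-(hydroxymethyl)-3-iodoacrylate
Conditions: MgI2, paraformaldehyde, CH2Cl2, 0 → 20 °C
Reagents that add atoms: magnesium diiodide ([Mg+2].[I-].[I-]); formaldehyde (C=O)
Why: MgI2-promoted iodo-aldol (β-iodo Morita–Baylis–Hillman) reaction, in which iodide adds to the propiolate and the resulting magnesium β-iodoallenolate is hydroxymethylated at its α-carbon, the chelated intermediate giving the Z isomer (iodine cis to the ester).

Step 11
Reactants: 17 methyl (Z)-2-(hydroxymethyl)-3-iodoacrylate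
Product: 18 methyl (Z)-2-{[(tert-butyldimethylsilyl)oxy]methyl}-3-iodoacrylate
Conditions: TBSCl, imidazole, CH2Cl2, 20 °C
Reagents that add atoms: TBSCl (CC(C)(C)[Si](C)(C)Cl)
Why: Standard silylation converts the allylic alcohol into a silyl ether that survives the chromium chemistry of step 12 yet can later leave from a samarium enolate.

Step 12
Reactants: 15 [(2S,4aS,6R,7S,9aS)-6,7-epoxy-4a,7-dimethyl-1-oxo-2-(2-oxoethyl)decahydro-1H-benzo[7]annulen-2-yl]methyl acetate; 18 methyl (Z)-2-{[(tert-butyldimethylsilyl)oxy]methyl}-3-iodoacrylate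
Product: 20 [(2S,4aS,6R,7S,9aS)-2-{[(2S)-4-{[(tert-butyldimethylsilyl)oxy]methyl}-5-oxo-2,5-dihydrofuran-2-yl]methyl}-6,7-epoxy-4a,7-dimethyl-1-oxodecahydro-1H-benzo[7]annulen-2-yl]methyl acetate, via hydroxy ester 19 (not isolated)
Conditions: CrCl2 (4 equiv), Kishi oxazoline–sulfonamide ligand (4 equiv) of the handedness that delivers the (S) carbinol, Et3N (4 equiv), NiCl2 (2 mol %), THF, 20 °C
Reagents that add atoms: none
Why: Asymmetric Nozaki–Hiyama–Kishi coupling, in which the vinylchromium reagent formed with retention of the Z geometry adds only to the aldehyde, the chiral sulfonamide ligand on chromium fixes the (S) carbinol centre C2 (the antipodal ligand would give the epimer), and the cis alkoxide–ester pair lactonises to the butenolide.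

Step 13
Reactants: 20 [(2S,4aS,6R,7S,9aS)-2-{[(2S)-4-{[(tert-butyldimethylsilyl)oxy]methyl}-5-oxo-2,5-dihydrofuran-2-yl]methyl}-6,7-epoxy-4a,7-dimethyl-1-oxodecahydro-1H-benzo[7]annulen-2-yl]methyl acetate
Product: 22 (2S,3S,4R,5S,6S,9S,12S,13R)-17-acetoxy-12,13-epoxy-4-hydroxycyath-18(20)-en-19,2-olide (target CNP0214540.1), via samarium enolate 21 (not isolated)
Conditions: SmI2 (2.5 equiv), HMPA (10 equiv), THF, −78 → 20 °C; then aq NH4Cl
Reagents that add atoms: none
Why: Proposed new method: SmI2 reduces the C4 ketone to a nucleophilic ketyl radical that adds 5-exo to the electrophilic β-carbon C3 of the butenolide on the face bearing the C1 tether (cis 5/5 fusion, so C2 dictates C3) and along the equatorial trajectory at C4 because the axial one is blocked by the syn-axial C6 methyl (trans-hydrindane with axial 4-OH, HMPA-saturated samarium preventing chelation to the acetate), after which the α-radical is reduced to the samarium enolate that expels silyloxide (E1cB) to unveil the exo-methylene, the closest known chemistry being the SmI2 ketyl–olefin cyclisation onto unsaturated esters and lactones combined with the β-elimination of samarium enolates.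

**Compound list**

1 | 2-hydroxy-3-methylcyclohex-2-en-1-one (enol of 3-methylcyclohexane-1,2-dione) | CC1=C(O)C(=O)CCC1 | starting material
2 | (E)-but-2-en-1-yl methyl carbonate | C/C=C/COC(=O)OC | starting material
3 | (S)-2-(but-3-en-2-yloxy)-3-methylcyclohex-2-en-1-one | C=C[C@H](C)OC1=C(C)CCCC1=O | intermediate
4 | (S)-6-[(E)-but-2-en-1-yl]-2-hydroxy-6-methylcyclohex-2-en-1-one | C/C=C/C[C@]1(C)CCC=C(O)C1=O | intermediate
5 | 4-bromo-2-methylbut-1-ene | C=C(C)CCBr | starting material
6 | (S)-6-[(E)-but-2-en-1-yl]-6-methyl-2-(trimethylsilyloxy)cyclohex-2-en-1-one | C/C=C/C[C@]1(C)CCC=C(O[Si](C)(C)C)C1=O | intermediate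
7 | (6S)-6-[(E)-but-2-en-1-yl]-6-methyl-1-(3-methylbut-3-en-1-yl)-2-(trimethylsilyloxy)cyclohex-2-en-1-ol (both C1 epimers) | C/C=C/C[C@]1(C)CCC=C(O[Si](C)(C)C)C1(O)CCC(C)=C | intermediate
8 | (3S)-3-[(E)-but-2-en-1-yl]-2-hydroxy-3-methyl-2-(3-methylbut-3-en-1-yl)cyclohexan-1-one (both C2 epimers) | C/C=C/C[C@]1(C)CCCC(=O)C1(O)CCC(C)=C | intermediate
9 | (4aS)-9a-hydroxy-4a,7-dimethyl-2,3,4,4a,5,8,9,9a-octahydro-1H-benzo[7]annulen-1-one (both C9a epimers) | CC1=CC[C@]2(C)CCCC(=O)C2(O)CC1 | intermediate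
10 | (4aS,9aS)-4a,7-dimethyl-2,3,4,4a,5,8,9,9a-octahydro-1H-benzo[7]annulen-1-one | O=C1CCC[C@@]2(C)CC=C(C)CC[C@H]12 | intermediate
11 | (4aS,9aS)-2-allyl-4a,7-dimethyl-2,3,4,4a,5,8,9,9a-octahydro-1H-benzo[7]annulen-1-one (C2 epimers) | C=CCC1CC[C@@]2(C)CC=C(C)CC[C@@H]2C1=O | intermediate
12 | (2S,4aS,9aS)-2-allyl-2-(hydroxymethyl)-4a,7-dimethyl-2,3,4,4a,5,8,9,9a-octahydro-1H-benzo[7]annulen-1-one | C=CC[C@]1(CO)CC[C@@]2(C)CC=C(C)CC[C@@H]2C1=O | intermediate
13 | [(2S,4aS,9aS)-2-allyl-4a,7-dimethyl-1-oxo-2,3,4,4a,5,8,9,9a-octahydro-1H-benzo[7]annulen-2-yl]methyl acetate | C=CC[C@]1(COC(C)=O)CC[C@@]2(C)CC=C(C)CC[C@@H]2C1=O | intermediate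
14 | [(2S,4aS,6R,7S,9aS)-2-allyl-6,7-epoxy-4a,7-dimethyl-1-oxodecahydro-1H-benzo[7]annulen-2-yl]methyl acetate | C=CC[C@]1(COC(C)=O)CC[C@@]2(C)C[C@H]3O[C@@]3(C)CC[C@@H]2C1=O | intermediate
15 | [(2S,4aS,6R,7S,9aS)-6,7-epoxy-4a,7-dimethyl-1-oxo-2-(2-oxoethyl)decahydro-1H-benzo[7]annulen-2-yl]methyl acetate | O=CC[C@]1(COC(C)=O)CC[C@@]2(C)C[C@H]3O[C@@]3(C)CC[C@@H]2C1=O | intermediate
16 | methyl propiolate | C#CC(=O)OC | starting material
17 | methyl (Z)-2-(hydroxymethyl)-3-iodoacrylate | COC(=O)/C(CO)=C\I | intermediate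
18 | methyl (Z)-2-{[(tert-butyldimethylsilyl)oxy]methyl}-3-iodoacrylate | COC(=O)/C(CO[Si](C)(C)C(C)(C)C)=C\I | intermediate
19 | methyl (2Z,4S)-5-[(2S,4aS,6R,7S,9aS)-2-(acetoxymethyl)-6,7-epoxy-4a,7-dimethyl-1-oxodecahydro-1H-benzo[7]annulen-2-yl]-2-{[(tert-butyldimethylsilyl)oxy]methyl}-4-hydroxypent-2-enoate (formed as its chromium alkoxide) | COC(=O)/C(CO[Si](C)(C)C(C)(C)C)=C\[C@@H](O)C[C@]1(COC(C)=O)CC[C@@]2(C)C[C@H]3O[C@@]3(C)CC[C@@H]2C1=O | intermediate
20 | [(2S,4aS,6R,7S,9aS)-2-{[(2S)-4-{[(tert-butyldimethylsilyl)oxy]methyl}-5-oxo-2,5-dihydrofuran-2-yl]methyl}-6,7-epoxy-4a,7-dimethyl-1-oxodecahydro-1H-benzo[7]annulen-2-yl]methyl acetate | CC(C)(C)[Si](C)(C)OCC1=C[C@H](C[C@]2(COC(C)=O)CC[C@@]3(C)C[C@H]4O[C@@]4(C)CC[C@@H]3C2=O)OC1=O | intermediate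
21 | cyclised bis(diiodosamarium) lactone enolate/C4 alkoxide still carrying the silyloxymethyl group | CC(C)(C)[Si](C)(C)OCC1=C(O[Sm](I)I)O[C@H]2C[C@]3(COC(C)=O)CC[C@@]4(C)C[C@H]5O[C@@]5(C)CC[C@@H]4[C@@]3(O[Sm](I)I)[C@@H]12 | intermediate
22 | (2S,3S,4R,5S,6S,9S,12S,13R)-17-acetoxy-12,13-epoxy-4-hydroxycyath-18(20)-en-19,2-olide (CNP0214540.1) | C=C1C(=O)O[C@H]2C[C@]3(COC(C)=O)CC[C@@]4(C)C[C@H]5O[C@@]5(C)CC[C@@H]4[C@@]3(O)[C@@H]12 | target

**Step count and risk**

Total: 13 steps. Longest linear sequence: 11 steps (1–9, 12, 13); steps 10 and 11 build fragment 18.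

The three steps most likely to fail are 13, 5 and 7.

For step 13, the ketyl may close to the wrong C4 epimer, the hindered ketone may simply be reduced, or the butenolide may be reduced first. The fallback makes C3 the nucleophile in a fluoride-triggered, open-transition-state allylsilane addition. It sets out from 20: HF·pyridine (THF, 0 °C) removes the silyl group to give [(2S,4aS,6R,7S,9aS)-6,7-epoxy-2-{[(2S)-4-(hydroxymethyl)-5-oxo-2,5-dihydrofuran-2-yl]methyl}-4a,7-dimethyl-1-oxodecahydro-1H-benzo[7]annulen-2-yl]methyl acetate F3. Palladium-catalysed silylation of this allylic alcohol with hexamethyldisilane (Pd(BF4)2(MeCN)4, DMSO–MeOH, 50 °C) gives [(2S,4aS,6R,7S,9aS)-6,7-epoxy-4a,7-dimethyl-1-oxo-2-{[(2S)-5-oxo-4-[(trimethylsilyl)methyl]-2,5-dihydrofuran-2-yl]methyl}decahydro-1H-benzo[7]annulen-2-yl]methyl acetate F4. Anhydrous fluoride (TASF, THF, −40 °C) then drives an intramolecular Hosomi–Sakurai-type attack of C3 on the C4 ketone with loss of Me3SiF, regenerating the exo-methylene and coming back to the route at 22.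

For step 5, kinetic protonation of the samarium enolate may favour the cis-fused ketone, and base equilibration is not expected to correct it reliably. The fallback forms the C5–H bond by syn hydrogenation instead. It sets out from 9: Burgess reagent (benzene, 50 °C) dehydrates the tertiary ketol, which can only eliminate towards C10, to the dienone (4aS)-4a,7-dimethyl-2,3,4,4a,5,8-hexahydro-1H-benzo[7]annulen-1-one F1. Hydrogenation (H2, 1 atm, palladium on carbon, EtOAc, 0 °C, stopped after one equivalent) should reduce the conjugated olefin before the isolated one, from the face opposite the angular methyl, and returns to the route at 10.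

For step 7, deprotonation of 11 may compete at C5 (scrambling the ring fusion), and the facial preference of formaldehyde may be modest. The fallback generates the C9 enolate regiospecifically by conjugate addition rather than deprotonation. It sets out from 10: α-methylenation (paraformaldehyde, N-methylanilinium trifluoroacetate, THF, reflux) gives (4aS,9aS)-4a,7-dimethyl-2-methylidene-2,3,4,4a,5,8,9,9a-octahydro-1H-benzo[7]annulen-1-one F2. Copper-catalysed 1,4-addition of vinylmagnesium bromide (CuBr·SMe2, THF, −78 °C) builds the allyl arm and leaves the magnesium enolate only at C9; it is trapped with gaseous CH2O to give 12 and then with Ac2O, returning to the route at 13.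

**Further compounds**

F1 | step 5 | (4aS)-4a,7-dimethyl-2,3,4,4a,5,8-hexahydro-1H-benzo[7]annulen-1-one | O=C1CCC[C@@]2(C)CC=C(C)CC=C12
F2 | step 7 | (4aS,9aS)-4a,7-dimethyl-2-methylidene-2,3,4,4a,5,8,9,9a-octahydro-1H-benzo[7]annulen-1-one | C=C1CC[C@@]2(C)CC=C(C)CC[C@@H]2C1=O
F3 | step 13 | [(2S,4aS,6R,7S,9aS)-6,7-epoxy-2-{[(2S)-4-(hydroxymethyl)-5-oxo-2,5-dihydrofuran-2-yl]methyl}-4a,7-dimethyl-1-oxodecahydro-1H-benzo[7]annulen-2-yl]methyl acetate | OCC1=C[C@H](C[C@]2(COC(C)=O)CC[C@@]3(C)C[C@H]4O[C@@]4(C)CC[C@@H]3C2=O)OC1=O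
F4 | step 13 | [(2S,4aS,6R,7S,9aS)-6,7-epoxy-4a,7-dimethyl-1-oxo-2-{[(2S)-5-oxo-4-[(trimethylsilyl)methyl]-2,5-dihydrofuran-2-yl]methyl}decahydro-1H-benzo[7]annulen-2-yl]methyl acetate | C[Si](C)(C)CC1=C[C@H](C[C@]2(COC(C)=O)CC[C@@]3(C)C[C@H]4O[C@@]4(C)CC[C@@H]3C2=O)OC1=O
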